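The plan rests on one disconnection: the trans-fused A/B decalin is opened at C5–C10 and C8–C9. The angular C20 methyl on C10, the trans C5–H and C11 on C9 cis to C20 are the retron of an intramolecular Diels–Alder reaction between an (E)-3-methyl enal (C9=C10, formyl C11) and a (1E,3E)-1-silyloxy diene (C5–C8) joined by the C1–C4 tether. One Lewis-acid-promoted, formyl-endo cycloaddition closes rings A and B, forms both bonds and sets C5, C8, C9 and C10 under control of C3 and C4. The precursor is an acyclic trienal bearing C3–OAc, quaternary C4 (CH3 and CO2Et as C19) and a C8 triisopropylsilyl dienol ether.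

Key step: step 14

Remark: labdane numbering is used for every atom (β = face of the C10 methyl, C20); the target SMILES is read as the normal-series labdane 3β-acetoxy-15-hydroxylabda-8(17),13E-dien-19-al, (3S,4R,5R,9S,10R), with the formyl group axial on C4 and cis to C20.

Step 1
Reactants: 1 geraniol
Product: 2 geranyl tert-butyldiphenylsilyl ether
Conditions: TBDPSCl (1.1 equiv), imidazole, DMF, 0 °C to rt
Reagents that add atoms: tert-butyl(chloro)diphenylsilane (TBDPSCl), CC(C)(C)[Si](Cl)(c1ccccc1)c1ccccc1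
Why: Imidazole-promoted silylation of a primary allylic alcohol; the TBDPS ether is chosen because it should survive periodic acid, SnCl2 and the two LDA dianion alkylations, which an ester on the C11 oxygen would not.

Step 2
Reactants: 2 geranyl tert-butyldiphenylsilyl ether
Product: 3 6,7-epoxygeranyl tert-butyldiphenylsilyl ether (racemic at the oxirane CH)
Conditions: mCPBA (1.05 equiv), CH2Cl2, −20 to 0 °C
Reagents that add atoms: 3-chloroperbenzoic acid (mCPBA), OOC(=O)c1cccc(Cl)c1
Why: Prilezhaev epoxidation should take the electron-rich remote alkene in preference to the alkene deactivated by the allylic oxygen; the new stereocentre is racemic and is destroyed in step 3.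

Step 3
Reactants: 3 6,7-epoxygeranyl tert-butyldiphenylsilyl ether
Product: 4 (4E)-6-[(tert-butyldiphenylsilyl)oxy]-4-methylhex-4-enal
Conditions: H5IO6 (1.2 equiv), THF/Et2O, 0 °C
Reagents that add atoms: none
Why: Periodic acid opens the epoxide and cleaves the resulting glycol (Malaprade-type cleavage) to the C3 aldehyde and acetone without touching the trisubstituted alkene or the silyl ether.

Step 4
Reactants: 4 (4E)-6-[(tert-butyldiphenylsilyl)oxy]-4-methylhex-4-enal; 5 ethyl diazoacetate
Product: 6 ethyl (6E)-8-[(tert-butyldiphenylsilyl)oxy]-6-methyl-3-oxooct-6-enoate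
Conditions: SnCl2 (10 mol%), CH2Cl2, rt
Reagents that add atoms: ethyl diazoacetate (5), CCOC(=O)C=[N+]=[N-]
Why: Roskamp homologation (Lewis-acid-catalysed addition of the diazoester to the aldehyde, 1,2-hydride shift and loss of N2) should give the β-keto ester directly, adding C4 and C19.

Step 5
Reactants: 6 ethyl (6E)-8-[(tert-butyldiphenylsilyl)oxy]-6-methyl-3-oxooct-6-enoate
Product: 7 ethyl (3S,6E)-8-[(tert-butyldiphenylsilyl)oxy]-3-hydroxy-6-methyloct-6-enoate
Conditions: H2 (50 atm), RuCl2[(S)-BINAP] (0.5 mol%), EtOH, 50 °C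
Reagents that add atoms: none
Why: Noyori asymmetric hydrogenation of a β-keto ester, in which the (S)-BINAP–Ru catalyst should set the (3S) carbinol (catalyst control) and leave the isolated trisubstituted alkene, which carries no free hydroxyl, unreduced.

Step 6
Reactants: 7 ethyl (3S,6E)-8-[(tert-butyldiphenylsilyl)oxy]-3-hydroxy-6-methyloct-6-enoate; 8 allyl bromide
Product: 10 ethyl (2S,3S,6E)-8-[(tert-butyldiphenylsilyl)oxy]-3-hydroxy-6-methyl-2-(prop-2-en-1-yl)oct-6-enoate, via dilithium alkoxide–enolate of 7 9 (not isolated)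
Conditions: LDA (2.2 equiv), THF, −78 to −20 °C; allyl bromide (1.3 equiv), DMPU, −78 to −15 °C; AcOH quench
Reagents that add atoms: allyl bromide (8), C=CCBr
Why: Fráter–Seebach alkylation, in which the chelated lithium alkoxide–enolate should be alkylated on the face away from the C3 side chain to give the 2,3-anti (2S,3S) product (substrate control from C3).

Step 7
Reactants: 10 ethyl (2S,3S,6E)-8-[(tert-butyldiphenylsilyl)oxy]-3-hydroxy-6-methyl-2-(prop-2-en-1-yl)oct-6-enoate; 11 iodomethane
Product: 13 ethyl (2R,3S,6E)-8-[(tert-butyldiphenylsilyl)oxy]-3-hydroxy-2,6-dimethyl-2-(prop-2-en-1-yl)oct-6-enoate, via dilithium alkoxide–enolate of 10 12 (not isolated)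
Conditions: LDA (2.5 equiv), THF, −78 to −15 °C; MeI (3 equiv), DMPU, −78 to −20 °C; AcOH quench
Reagents that add atoms: iodomethane (11), CI
Why: Second Fráter–Seebach alkylation, in which the re-formed chelated dianion should again be attacked anti to the C3 chain, so methyl enters where allyl stood and the quaternary (2R) centre carries allyl (C5) syn and methyl (C18) anti to the C3 oxygen, which is why allyl is introduced first.

Step 8
Reactants: 13 ethyl (2R,3S,6E)-8-[(tert-butyldiphenylsilyl)oxy]-3-hydroxy-2,6-dimethyl-2-(prop-2-en-1-yl)oct-6-enoate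
Product: 14 ethyl (2R,3S,6E)-3,8-dihydroxy-2,6-dimethyl-2-(prop-2-en-1-yl)oct-6-enoate
Conditions: TBAF/AcOH (1:1, 1.5 equiv), THF, rt
Reagents that add atoms: none
Why: Fluoride desilylation of the primary silyl ether, buffered with acetic acid so that the β-hydroxy ester with its quaternary α-carbon is not exposed to base (no retro-aldol).

Step 9
Reactants: 14 ethyl (2R,3S,6E)-3,8-dihydroxy-2,6-dimethyl-2-(prop-2-en-1-yl)oct-6-enoate
Product: 15 ethyl (2R,3S,6E)-3,8-diacetoxy-2,6-dimethyl-2-(prop-2-en-1-yl)oct-6-enoate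
Conditions: Ac2O (4 equiv), DMAP (0.2 equiv), pyridine, rt
Reagents that add atoms: acetic anhydride, CC(=O)OC(C)=O
Why: DMAP-catalysed acylation of both hydroxyls; the C3 acetate blocks 5-exo oxa-Michael addition to the enal of step 10 and later serves as the equatorial control group, and the C11 acetate is a mask that can be removed in the presence of a silyl dienol ether.

Step 10
Reactants: 15 ethyl (2R,3S,6E)-3,8-diacetoxy-2,6-dimethyl-2-(prop-2-en-1-yl)oct-6-enoate; 16 crotonaldehyde
Product: 17 ethyl (2R,3S,6E)-3,8-diacetoxy-2,6-dimethyl-2-[(2E)-4-oxobut-2-en-1-yl]oct-6-enoate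
Conditions: Hoveyda–Grubbs II (5 mol%), crotonaldehyde (8 equiv), CH2Cl2, 40 °C
Reagents that add atoms: crotonaldehyde (16), C/C=C/C=O
Why: Olefin cross-metathesis of the monosubstituted alkene with excess crotonaldehyde should give the (E)-enal (C5–C8), the trisubstituted C9=C10 alkene being unreactive toward the catalyst.

Step 11
Reactants: 17 ethyl (2R,3S,6E)-3,8-diacetoxy-2,6-dimethyl-2-[(2E)-4-oxobut-2-en-1-yl]oct-6-enoate
Product: 18 ethyl (2R,3S,6E)-3,8-diacetoxy-2,6-dimethyl-2-[(1E,3E)-4-(triisopropylsilyloxy)buta-1,3-dien-1-yl]oct-6-enoate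
Conditions: TIPSOTf (1.3 equiv), Et3N (2 equiv), Et2O, −78 to 0 °C
Reagents that add atoms: triisopropylsilyl triflate (TIPSOTf), CC(C)[Si](OS(=O)(=O)C(F)(F)F)(C(C)C)C(C)C
Why: Soft enolisation (O-silylation of the enal, then γ-deprotonation at C5 by the amine) should give the silyl dienol ether, (1E) from the s-trans enal and (3E) because the quaternary C4 avoids the inside position, and it is done while C11 is still an acetate because an enal at C11 would be dienolised as well.

Step 12
Reactants: 18 ethyl (2R,3S,6E)-3,8-diacetoxy-2,6-dimethyl-2-[(1E,3E)-4-(triisopropylsilyloxy)buta-1,3-dien-1-yl]oct-6-enoate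
Product: 19 ethyl (2R,3S,6E)-3-acetoxy-8-hydroxy-2,6-dimethyl-2-[(1E,3E)-4-(triisopropylsilyloxy)buta-1,3-dien-1-yl]oct-6-enoate
Conditions: K2CO3 (0.2 equiv), MeOH, 0 °C
Reagents that add atoms: none
Why: Zemplén-type transesterification should remove the unhindered primary allylic acetate much faster than it touches the neopentyl-like C3 acetate, the α-quaternary ethyl ester or the bulky TIPS dienol ether (TIPS is chosen for this reason).

Step 13
Reactants: 19 ethyl (2R,3S,6E)-3-acetoxy-8-hydroxy-2,6-dimethyl-2-[(1E,3E)-4-(triisopropylsilyloxy)buta-1,3-dien-1-yl]oct-6-enoate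
Product: 20 ethyl (2R,3S,6E)-3-acetoxy-2,6-dimethyl-8-oxo-2-[(1E,3E)-4-(triisopropylsilyloxy)buta-1,3-dien-1-yl]oct-6-enoate (acyclic trienal)
Conditions: MnO2 (20 equiv), CH2Cl2, rt
Reagents that add atoms: none
Why: MnO2 oxidation is selective for the allylic alcohol and should give the (E)-enal without double-bond isomerisation (as for geraniol to geranial) under neutral conditions that spare the silyl dienol ether.

Step 14
Reactants: 20 ethyl (2R,3S,6E)-3-acetoxy-2,6-dimethyl-8-oxo-2-[(1E,3E)-4-(triisopropylsilyloxy)buta-1,3-dien-1-yl]oct-6-enoate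
Product: 21 ethyl 3β-acetoxy-11-oxo-8β-(triisopropylsilyloxy)-12,13,14,15,16,17-hexanorlabd-6-en-19-oate (trans-fused octalin; 5α-H, 9α-H, 10β-CH3)
Conditions: Me2AlCl (2.5 equiv), CH2Cl2, −78 to −30 °C; Et3N then aq. NaHCO3
Reagents that add atoms: none
Why: Coordination of Me2AlCl to the formyl oxygen lowers the enal LUMO and a concerted but asynchronous [4+2] cycloaddition follows in which the electron-rich diene terminus C5 bonds to the β-carbon C10 ahead of C8–C9; the closest precedent is the Lewis-acid-promoted type 1 intramolecular Diels–Alder reaction of 1,7,9-decatrienes carrying a terminally activated (E)-dienophile, which gives trans-fused decalins with an angular methyl. Ring A closes as the tether ring (the C1–C4 chain folding as a chair between C10 and C5) and ring B as the new cyclohexene formed across the diene. The (E)-enal geometry fixes C11 on C9 cis to the C10 methyl, formyl-endo addition with the tether anti gives H5 trans to that methyl, and the (1E)-enol ether geometry places the C8 oxygen cis to C11 (C8 is later made trigonal). The selectivity that matters is the diene face relative to C3 and C4: the productive chair has C3–OAc equatorial and lets the flat CO2Et, not the methyl, occupy the axial site on C4 that lies syn to the incoming C10 methyl. The two oxygenated positions are kept as separate acyclic groups on purpose, since a six-membered 3,19-acetal could sit as a strain-free chair only with C3–O axial and would then steer the diene to the wrong face. Endo selectivity should follow from the Lewis acid and from the chair tether, as in the known cases.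

Step 15
Reactants: 21 ethyl 3β-acetoxy-11-oxo-8β-(triisopropylsilyloxy)-12,13,14,15,16,17-hexanorlabd-6-en-19-oate
Product: 22 ethyl 3β-acetoxy-11-oxo-8β-(triisopropylsilyloxy)-12,13,14,15,16,17-hexanorlabdan-19-oate
Conditions: H2 (1 atm), 10% Pd/C, EtOAc, rt
Reagents that add atoms: none
Why: Heterogeneous catalytic hydrogenation of the cis-disubstituted ring alkene creates no stereocentre and should leave the aldehyde, esters and silyl ether untouched under neutral conditions.

Step 16
Reactants: 22 ethyl 3β-acetoxy-11-oxo-8β-(triisopropylsilyloxy)-12,13,14,15,16,17-hexanorlabdan-19-oate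
Product: 23 ethyl 3β-acetoxy-8β-(triisopropylsilyloxy)-13,14,15,16,17-pentanorlabd-11-en-19-oate
Conditions: Zn, CH2Br2, TiCl4 (pre-formed Lombardo reagent), THF/CH2Cl2, 0 °C to rt
Reagents that add atoms: dibromomethane, BrCBr
Why: Lombardo methylenation converts the aldehyde into the C11=C12 vinyl group under non-basic conditions, which should avoid epimerisation at C9 and E1cB loss of the anti-periplanar C8 silyloxy group and does not attack the acetate or the ester.

Step 17
Reactants: 23 ethyl 3β-acetoxy-8β-(triisopropylsilyloxy)-13,14,15,16,17-pentanorlabd-11-en-19-oate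
Product: 24 ethyl 3β-acetoxy-8β-hydroxy-13,14,15,16,17-pentanorlabd-11-en-19-oate
Conditions: TBAF (2 equiv), THF, rt
Reagents that add atoms: none
Why: Fluoride desilylation of the secondary TIPS ether is placed before the C15 silyl ether enters the molecule, so that no differentiation between two silyl ethers is needed later.

Step 18
Reactants: 25 but-2-yn-1-ol
Product: 26 (but-2-yn-1-yloxy)(tert-butyl)diphenylsilane
Conditions: TBDPSCl (1.05 equiv), imidazole, DMF, rt
Reagents that add atoms: tert-butyl(chloro)diphenylsilane (TBDPSCl), CC(C)(C)[Si](Cl)(c1ccccc1)c1ccccc1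
Why: Imidazole-promoted silylation of a primary alcohol; the TBDPS ether will carry the C15 oxygen through oxidation, methylenation and hydride reduction.

Step 19
Reactants: 26 (but-2-yn-1-yloxy)(tert-butyl)diphenylsilane
Product: 28 tert-butyl{[(2E)-3-iodobut-2-en-1-yl]oxy}diphenylsilane, via (E)-alkenylzirconocene chloride 27 (not isolated)
Conditions: Cp2Zr(H)Cl (1.5 equiv), THF, rt to 40 °C; then I2, 0 °C
Reagents that add atoms: iodine, II
Why: Hydrozirconation with the Schwartz reagent adds Zr–H syn and, after equilibration, should place zirconium on the carbon next to the methyl group, so that iodinolysis with retention gives the (E)-vinyl iodide.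

Step 20
Reactants: 24 ethyl 3β-acetoxy-8β-hydroxy-13,14,15,16,17-pentanorlabd-11-en-19-oate; 28 tert-butyl{[(2E)-3-iodobut-2-en-1-yl]oxy}diphenylsilane
Product: 30 ethyl 3β-acetoxy-15-(tert-butyldiphenylsilyloxy)-8β-hydroxy-17-norlabd-13(E)-en-19-oate, via B-alkyl-9-BBN borane 29 (not isolated)
Conditions: 9-BBN-H (2.5 equiv), THF, rt; then 28, Pd(dppf)Cl2 (5 mol%), AsPh3, aq. K3PO4, DMF, rt
Reagents that add atoms: none
Why: Anti-Markovnikov hydroboration of the only alkene puts boron on C12 and the B-alkyl Suzuki–Miyaura coupling with the vinyl iodide should form C12–C13 with retention of the (E)-geometry, the excess borane tolerating the free C8 hydroxyl.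

Step 21
Reactants: 30 ethyl 3β-acetoxy-15-(tert-butyldiphenylsilyloxy)-8β-hydroxy-17-norlabd-13(E)-en-19-oate
Product: 31 ethyl 3β-acetoxy-15-(tert-butyldiphenylsilyloxy)-8-oxo-17-norlabd-13(E)-en-19-oate
Conditions: Dess–Martin periodinane (1.5 equiv), CH2Cl2, rt
Reagents that add atoms: none
Why: Dess–Martin oxidation of the only free hydroxyl; the C9 side chain is equatorial and therefore already in the stable configuration next to the new ketone.

Step 22
Reactants: 31 ethyl 3β-acetoxy-15-(tert-butyldiphenylsilyloxy)-8-oxo-17-norlabd-13(E)-en-19-oate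
Product: 32 ethyl 3β-acetoxy-15-(tert-butyldiphenylsilyloxy)labda-8(17),13(E)-dien-19-oate
Conditions: Zn, CH2Br2, TiCl4 (pre-formed Lombardo reagent), THF/CH2Cl2, rt
Reagents that add atoms: dibromomethane, BrCBr
Why: Lombardo methylenation is suited to hindered enolisable ketones and, being non-basic, should install the C8(17) methylene without epimerising C9 or attacking the acetate, the ester or the silyl ether.

Step 23
Reactants: 32 ethyl 3β-acetoxy-15-(tert-butyldiphenylsilyloxy)labda-8(17),13(E)-dien-19-oate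
Product: 33 15-(tert-butyldiphenylsilyloxy)labda-8(17),13(E)-diene-3β,19-diol
Conditions: LiAlH4 (3 equiv), THF, 0 °C to rt
Reagents that add atoms: none
Why: Hydride reduction should convert the hindered axial ester into the C19 alcohol and cleave the C3 acetate in the same operation, while the alkenes and the silyl ether are not reduced.

Step 24
Reactants: 33 15-(tert-butyldiphenylsilyloxy)labda-8(17),13(E)-diene-3β,19-diol
Product: 34 15-(tert-butyldiphenylsilyloxy)-3β-hydroxylabda-8(17),13(E)-dien-19-al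
Conditions: TEMPO (0.2 equiv), PhI(OAc)2 (1.3 equiv), CH2Cl2, rt
Reagents that add atoms: none
Why: Oxoammonium (TEMPO) oxidation is strongly selective for primary over secondary alcohols and stops at the aldehyde, so the C19 alcohol should be oxidised while the hindered C3 hydroxyl remains.

Step 25
Reactants: 34 15-(tert-butyldiphenylsilyloxy)-3β-hydroxylabda-8(17),13(E)-dien-19-al
Product: 35 3β-acetoxy-15-(tert-butyldiphenylsilyloxy)labda-8(17),13(E)-dien-19-al
Conditions: Ac2O (3 equiv), DMAP (0.1 equiv), pyridine, CH2Cl2, rt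
Reagents that add atoms: acetic anhydride, CC(=O)OC(C)=O
Why: DMAP-catalysed acetylation of the only free hydroxyl; the non-enolisable aldehyde on quaternary C4 cannot epimerise or eliminate.

Step 26
Reactants: 35 3β-acetoxy-15-(tert-butyldiphenylsilyloxy)labda-8(17),13(E)-dien-19-al
Product: 36 3β-acetoxy-15-hydroxylabda-8(17),13(E)-dien-19-al (target)
Conditions: TBAF/AcOH (1:1, 2 equiv), THF, rt
Reagents that add atoms: none
Why: Acetic-acid-buffered fluoride desilylation should free the C15 allylic alcohol without acetate cleavage or migration and without affecting the aldehyde or the two alkenes.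

Compound list
1 | geraniol, (2E)-3,7-dimethylocta-2,6-dien-1-ol | CC(C)=CCC/C(C)=C/CO | starting material
2 | geranyl tert-butyldiphenylsilyl ether | CC(C)=CCC/C(C)=C/CO[Si](c1ccccc1)(c1ccccc1)C(C)(C)C | intermediate
3 | tert-butyl{[(2E)-5-(3,3-dimethyloxiran-2-yl)-3-methylpent-2-en-1-yl]oxy}diphenylsilane (racemic at the oxirane CH) | CC1(C)OC1CC/C(C)=C/CO[Si](c1ccccc1)(c1ccccc1)C(C)(C)C | intermediate
4 | (4E)-6-[(tert-butyldiphenylsilyl)oxy]-4-methylhex-4-enal | O=CCC/C(C)=C/CO[Si](c1ccccc1)(c1ccccc1)C(C)(C)C | intermediate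
5 | ethyl diazoacetate | CCOC(=O)C=[N+]=[N-] | starting material
6 | ethyl (6E)-8-[(tert-butyldiphenylsilyl)oxy]-6-methyl-3-oxooct-6-enoate | CCOC(=O)CC(=O)CC/C(C)=C/CO[Si](c1ccccc1)(c1ccccc1)C(C)(C)C | intermediate
7 | ethyl (3S,6E)-8-[(tert-butyldiphenylsilyl)oxy]-3-hydroxy-6-methyloct-6-enoate | CCOC(=O)C[C@@H](O)CC/C(C)=C/CO[Si](c1ccccc1)(c1ccccc1)C(C)(C)C | intermediate
8 | allyl bromide, 3-bromoprop-1-ene | C=CCBr | starting material
9 | dilithium alkoxide–enolate of 7 (chelated dianion) | [Li+].[Li+].CCO/C([O-])=C/[C@@H]([O-])CC/C(C)=C/CO[Si](c1ccccc1)(c1ccccc1)C(C)(C)C | intermediate (not isolated)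
10 | ethyl (2S,3S,6E)-8-[(tert-butyldiphenylsilyl)oxy]-3-hydroxy-6-methyl-2-(prop-2-en-1-yl)oct-6-enoate | CCOC(=O)[C@@H](CC=C)[C@@H](O)CC/C(C)=C/CO[Si](c1ccccc1)(c1ccccc1)C(C)(C)C | intermediate
11 | iodomethane | CI | starting material
12 | dilithium alkoxide–enolate of 10 (chelated dianion) | [Li+].[Li+].CCO/C([O-])=C(\CC=C)[C@@H]([O-])CC/C(C)=C/CO[Si](c1ccccc1)(c1ccccc1)C(C)(C)C | intermediate (not isolated)
13 | ethyl (2R,3S,6E)-8-[(tert-butyldiphenylsilyl)oxy]-3-hydroxy-2,6-dimethyl-2-(prop-2-en-1-yl)oct-6-enoate | CCOC(=O)[C@](C)(CC=C)[C@@H](O)CC/C(C)=C/CO[Si](c1ccccc1)(c1ccccc1)C(C)(C)C | intermediate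
14 | ethyl (2R,3S,6E)-3,8-dihydroxy-2,6-dimethyl-2-(prop-2-en-1-yl)oct-6-enoate | CCOC(=O)[C@](C)(CC=C)[C@@H](O)CC/C(C)=C/CO | intermediate
15 | ethyl (2R,3S,6E)-3,8-diacetoxy-2,6-dimethyl-2-(prop-2-en-1-yl)oct-6-enoate | CCOC(=O)[C@](C)(CC=C)[C@@H](OC(C)=O)CC/C(C)=C/COC(C)=O | intermediate
16 | crotonaldehyde, (2E)-but-2-enal | C/C=C/C=O | starting material
17 | ethyl (2R,3S,6E)-3,8-diacetoxy-2,6-dimethyl-2-[(2E)-4-oxobut-2-en-1-yl]oct-6-enoate | CCOC(=O)[C@](C)(C/C=C/C=O)[C@@H](OC(C)=O)CC/C(C)=C/COC(C)=O | intermediate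
18 | ethyl (2R,3S,6E)-3,8-diacetoxy-2,6-dimethyl-2-[(1E,3E)-4-(triisopropylsilyloxy)buta-1,3-dien-1-yl]oct-6-enoate | CCOC(=O)[C@](C)(/C=C/C=C/O[Si](C(C)C)(C(C)C)C(C)C)[C@@H](OC(C)=O)CC/C(C)=C/COC(C)=O | intermediate
19 | ethyl (2R,3S,6E)-3-acetoxy-8-hydroxy-2,6-dimethyl-2-[(1E,3E)-4-(triisopropylsilyloxy)buta-1,3-dien-1-yl]oct-6-enoate | CCOC(=O)[C@](C)(/C=C/C=C/O[Si](C(C)C)(C(C)C)C(C)C)[C@@H](OC(C)=O)CC/C(C)=C/CO | intermediate
20 | ethyl (2R,3S,6E)-3-acetoxy-2,6-dimethyl-8-oxo-2-[(1E,3E)-4-(triisopropylsilyloxy)buta-1,3-dien-1-yl]oct-6-enoate (key-step precursor) | CCOC(=O)[C@](C)(/C=C/C=C/O[Si](C(C)C)(C(C)C)C(C)C)[C@@H](OC(C)=O)CC/C(C)=C/C=O | intermediate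
21 | ethyl 3β-acetoxy-11-oxo-8β-(triisopropylsilyloxy)-12,13,14,15,16,17-hexanorlabd-6-en-19-oate (key-step product) | [C@H]1(O[Si](C(C)C)(C(C)C)C(C)C)C=C[C@H]2[C@@](C)(C(=O)OCC)[C@@H](OC(C)=O)CC[C@]2(C)[C@H]1C=O | intermediate
22 | ethyl 3β-acetoxy-11-oxo-8β-(triisopropylsilyloxy)-12,13,14,15,16,17-hexanorlabdan-19-oate | [C@H]1(O[Si](C(C)C)(C(C)C)C(C)C)CC[C@H]2[C@@](C)(C(=O)OCC)[C@@H](OC(C)=O)CC[C@]2(C)[C@H]1C=O | intermediate
23 | ethyl 3β-acetoxy-8β-(triisopropylsilyloxy)-13,14,15,16,17-pentanorlabd-11-en-19-oate | [C@H]1(O[Si](C(C)C)(C(C)C)C(C)C)CC[C@H]2[C@@](C)(C(=O)OCC)[C@@H](OC(C)=O)CC[C@]2(C)[C@H]1C=C | intermediate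
24 | ethyl 3β-acetoxy-8β-hydroxy-13,14,15,16,17-pentanorlabd-11-en-19-oate | [C@H]1(O)CC[C@H]2[C@@](C)(C(=O)OCC)[C@@H](OC(C)=O)CC[C@]2(C)[C@H]1C=C | intermediate
25 | but-2-yn-1-ol | CC#CCO | starting material
26 | (but-2-yn-1-yloxy)(tert-butyl)diphenylsilane | CC#CCO[Si](c1ccccc1)(c1ccccc1)C(C)(C)C | intermediate
27 | chloridobis(cyclopentadienyl)[(2E)-4-(tert-butyldiphenylsilyloxy)but-2-en-2-yl]zirconium (Cp rings drawn σ-bonded) | C/C(=C\CO[Si](c1ccccc1)(c1ccccc1)C(C)(C)C)[Zr](Cl)(C1C=CC=C1)C1C=CC=C1 | intermediate (not isolated)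
28 | tert-butyl{[(2E)-3-iodobut-2-en-1-yl]oxy}diphenylsilane | C/C(I)=C\CO[Si](c1ccccc1)(c1ccccc1)C(C)(C)C | intermediate
29 | ethyl 3β-acetoxy-12-(9-borabicyclo[3.3.1]nonan-9-yl)-8β-hydroxy-13,14,15,16,17-pentanorlabdan-19-oate | [C@H]1(O)CC[C@H]2[C@@](C)(C(=O)OCC)[C@@H](OC(C)=O)CC[C@]2(C)[C@H]1CCB1C2CCCC1CCC2 | intermediate (not isolated)
30 | ethyl 3β-acetoxy-15-(tert-butyldiphenylsilyloxy)-8β-hydroxy-17-norlabd-13(E)-en-19-oate | [C@H]1(O)CC[C@H]2[C@@](C)(C(=O)OCC)[C@@H](OC(C)=O)CC[C@]2(C)[C@H]1CC/C(C)=C/CO[Si](c1ccccc1)(c1ccccc1)C(C)(C)C | intermediate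
31 | ethyl 3β-acetoxy-15-(tert-butyldiphenylsilyloxy)-8-oxo-17-norlabd-13(E)-en-19-oate | O=C1CC[C@H]2[C@@](C)(C(=O)OCC)[C@@H](OC(C)=O)CC[C@]2(C)[C@H]1CC/C(C)=C/CO[Si](c1ccccc1)(c1ccccc1)C(C)(C)C | intermediate
32 | ethyl 3β-acetoxy-15-(tert-butyldiphenylsilyloxy)labda-8(17),13(E)-dien-19-oate | C=C1CC[C@H]2[C@@](C)(C(=O)OCC)[C@@H](OC(C)=O)CC[C@]2(C)[C@H]1CC/C(C)=C/CO[Si](c1ccccc1)(c1ccccc1)C(C)(C)C | intermediate
33 | 15-(tert-butyldiphenylsilyloxy)labda-8(17),13(E)-diene-3β,19-diol | C=C1CC[C@H]2[C@@](C)(CO)[C@@H](O)CC[C@]2(C)[C@H]1CC/C(C)=C/CO[Si](c1ccccc1)(c1ccccc1)C(C)(C)C | intermediate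
34 | 15-(tert-butyldiphenylsilyloxy)-3β-hydroxylabda-8(17),13(E)-dien-19-al | C=C1CC[C@H]2[C@@](C)(C=O)[C@@H](O)CC[C@]2(C)[C@H]1CC/C(C)=C/CO[Si](c1ccccc1)(c1ccccc1)C(C)(C)C | intermediate
35 | 3β-acetoxy-15-(tert-butyldiphenylsilyloxy)labda-8(17),13(E)-dien-19-al | C=C1CC[C@H]2[C@@](C)(C=O)[C@@H](OC(C)=O)CC[C@]2(C)[C@H]1CC/C(C)=C/CO[Si](c1ccccc1)(c1ccccc1)C(C)(C)C | intermediate
36 | 3β-acetoxy-15-hydroxylabda-8(17),13(E)-dien-19-al, (3S,4R,5R,9S,10R), CNP0185120.1 | C=C1CC[C@H]2[C@@](C)(C=O)[C@@H](OC(C)=O)CC[C@]2(C)[C@H]1CC/C(C)=C/CO | target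

Total step count: 26 (24 in the main line and 2 for the vinyl iodide branch).
Longest linear sequence: 24 steps (steps 1–17 and 20–26, from geraniol).

Steps most likely to fail

Step 14 (key cycloaddition). The diene face may be selected only weakly, because the equatorial preference of C3–OAc and the axial tolerance of CO2Et are both small. The Lewis acid may also ionise or desilylate the dienol ether, or a stepwise Michael addition may stop before ring B closes. Fallback: stereocontrol is moved from the substrate to the reagent. Trienal 20 would be cyclised with a chiral cationic oxazaborolidinium Lewis acid (proline-derived oxazaborolidine activated by triflimide, CH2Cl2, −78 °C), a known catalyst class for enal Diels–Alder reactions, including intramolecular ones and those of silyloxy dienes. The catalyst antipode would be chosen so that its facial preference reinforces that of C3/C4. The fallback sets out from 20 and returns at adduct 21; no new compound arises (F0).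

Step 7 (quaternary alkylation). Deprotonation of the hindered α-allyl ester may be incomplete, the alkoxide may undergo retro-aldol cleavage on warming, or facial discrimination at the tetrasubstituted enolate may erode. Fallback: a β-lactone enolate alkylation, setting out from 10. Saponification (LiOH, THF/H2O) would give (2S,3S,6E)-8-[(tert-butyldiphenylsilyl)oxy]-3-hydroxy-6-methyl-2-(prop-2-en-1-yl)oct-6-enoic acid F1. Carboxyl-activating lactonisation (PhSO2Cl, pyridine, 0 °C, retention at C3) would give the trans-β-lactone (3S,4S)-4-{(3E)-5-[(tert-butyldiphenylsilyl)oxy]-3-methylpent-3-en-1-yl}-3-(prop-2-en-1-yl)oxetan-2-one F2. Its enolate (LDA, THF, −78 °C) is known to be alkylated anti to the ring substituent, so iodomethane should give the (3R,4S)-3-methyl-3-allyl lactone F3 with the same C4 configuration as in 13. Ethanolysis by acyl–oxygen cleavage (K2CO3, EtOH, 0 °C) returns to 13.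

Step 24 (chemoselective oxidation). Oxoammonium oxidation of the neopentyl, axial C19 alcohol may be slow, and forcing it may erode the primary/secondary selectivity. Fallback: the two hydroxyls are differentiated by protection, setting out from diol 33. Silylation of the primary alcohol (TESCl, imidazole, CH2Cl2, −20 °C) would give 15-(tert-butyldiphenylsilyloxy)-19-(triethylsilyloxy)labda-8(17),13(E)-dien-3β-ol F4. Acetylation (Ac2O, DMAP, pyridine) would give 3β-acetoxy-15-(tert-butyldiphenylsilyloxy)-19-(triethylsilyloxy)labda-8(17),13(E)-diene F5. Selective removal of the triethylsilyl ether (AcOH/THF/H2O, rt; the TBDPS ether survives) would give 3β-acetoxy-15-(tert-butyldiphenylsilyloxy)labda-8(17),13(E)-dien-19-ol F6. Dess–Martin oxidation then gives 35, where the route is rejoined after step 25.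

Further compounds
F0 | step 14 | none | none
F1 | step 7 | (2S,3S,6E)-8-[(tert-butyldiphenylsilyl)oxy]-3-hydroxy-6-methyl-2-(prop-2-en-1-yl)oct-6-enoic acid | OC(=O)[C@@H](CC=C)[C@@H](O)CC/C(C)=C/CO[Si](c1ccccc1)(c1ccccc1)C(C)(C)C
F2 | step 7 | (3S,4S)-4-{(3E)-5-[(tert-butyldiphenylsilyl)oxy]-3-methylpent-3-en-1-yl}-3-(prop-2-en-1-yl)oxetan-2-one | O=C1O[C@@H](CC/C(C)=C/CO[Si](c2ccccc2)(c2ccccc2)C(C)(C)C)[C@@H]1CC=C
F3 | step 7 | (3R,4S)-4-{(3E)-5-[(tert-butyldiphenylsilyl)oxy]-3-methylpent-3-en-1-yl}-3-methyl-3-(prop-2-en-1-yl)oxetan-2-one | O=C1O[C@@H](CC/C(C)=C/CO[Si](c2ccccc2)(c2ccccc2)C(C)(C)C)[C@@]1(C)CC=C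
F4 | step 24 | 15-(tert-butyldiphenylsilyloxy)-19-(triethylsilyloxy)labda-8(17),13(E)-dien-3β-ol | C=C1CC[C@H]2[C@@](C)(CO[Si](CC)(CC)CC)[C@@H](O)CC[C@]2(C)[C@H]1CC/C(C)=C/CO[Si](c1ccccc1)(c1ccccc1)C(C)(C)C
F5 | step 24 | 3β-acetoxy-15-(tert-butyldiphenylsilyloxy)-19-(triethylsilyloxy)labda-8(17),13(E)-diene | C=C1CC[C@H]2[C@@](C)(CO[Si](CC)(CC)CC)[C@@H](OC(C)=O)CC[C@]2(C)[C@H]1CC/C(C)=C/CO[Si](c1ccccc1)(c1ccccc1)C(C)(C)C
F6 | step 24 | 3β-acetoxy-15-(tert-butyldiphenylsilyloxy)labda-8(17),13(E)-dien-19-ol | C=C1CC[C@H]2[C@@](C)(CO)[C@@H](OC(C)=O)CC[C@]2(C)[C@H]1CC/C(C)=C/CO[Si](c1ccccc1)(c1ccccc1)C(C)(C)C
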